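The numbers in the tables are simulated on assumed constants, and the scatter is random.

Millimolar, not peak height, is the unit for this flask: 0.20 mM of substrate meets 0.240 mM of reagent and 0.240 mM of scavenger, and the green run is this same flask followed to 3.00 min.

green run (percent of the substrate charged)

| time / min | substrate / % | target / % |
|---|---|---|
| 0.167 | 17.8 | 14.1 |
| 0.500 | 3.6 | 14.0 |
| 0.833 | 3.3 | 11.9 |
| 1.33 | 2.0 | 12.9 |
| 2.00 | 3.1 | 15.1 |
| 2.50 | 1.6 | 11.6 |
| 3.00 | 2.2 | 14.1 |

(each reading ± 1 percentage point)

- what has gone from substrate into another species counts as reacted, even if it can come back
- the earlier runs do not show how much of reagent is bound; that part of a forecast is a guess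

- part of the substrate that has reacted at 10 min
- share of the unused reagent that is free and not bound as idle adduct, at 10 min

Substrate reads 17.8% at 0.167 min, which gives an apparent first-order constant k = 10.3 min⁻¹, as a reading. At 3.00 min, substrate reads 2.2% and target 14.1%, so by these two readings about 83.7% of the charge sits in forms not read.

The end state comes first. Substrate is the limiting reagent if one reagent consumes one substrate. Suppose each reacted substrate also frees one partner, which scavenger catches or reagent holds as idle adduct. The rule is then the scavenger margin M, the scavenger charge less the substrate charge 0.0400 mM. Scavenger exceeds the partner that can form, so reagent should stay free, and at least 0.0400 mM of it should remain.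

The objection is the stall. Even with no more reagent than that, the pseudo-first-order constant is 1.72 min⁻¹, a half-life of 0.403 min, yet substrate reads merely 3.6% at 0.500 min and 2.2% at 3.00 min. Bound reagent is one reading of this, but with M positive the scavenger charge covers the partner, so little reagent is expected to be bound. A reversible store of substrate, counted as reacted and returning slowly, fits the stall too, and it makes k larger than the reagent step's own constant. My reckoning for 10 min is therefore about 97.8% reacted, taken from the last reading, and, as a guess, a free share near 100%.

The forecast stands at 98% reacted, close to my figure, but parts on the free share, 10%, taking as likeliest that “free reagent has been almost entirely removed”. The flask gives 99.4% and >99.9%.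

    substrate + reagent → intermediate + released group (k = 540 M⁻¹ s⁻¹)
    intermediate ⇌ target (K = 0.730, k = 0.125 s⁻¹)
    intermediate ⇌ isomer of the product (K = 2.54, k = 0.0521 s⁻¹)
    reagent + released group ⇌ idle adduct, settled at all times (K = 6400 M⁻¹)
    scavenger + released group → scavenged by-product (k = 52400 M⁻¹ s⁻¹)
    substrate ⇌ dormant form (K = 7.75, k = 0.0880 s⁻¹)

At 10.0 min in this flask, released group has a half-life against scavenger of 0.25 s, far shorter than the 0.179 min by which half of its release is done. Idle adduct then stands at 4.13 × 10⁻⁶ mM, with reagent at 22.1% of its charge. M over the scavenger charge is 16.7%, and this flask holds 16.7% of its scavenger at 100 min. The neighbour flask with 0.060 mM of scavenger has M = −0.140 mM: at 10.0 min its scavenger stands at 0%, its released group at 0.0976 mM, its idle adduct at 0.0229 mM, and its free share at 61.5%.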